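**Retrosynthetic overview**
- The oxane is cut at the O1–C6 bond. C6 is benzylic to the 4-hydroxy-3,5-dimethoxyphenyl ring and para to its free OH, so it is a latent p-quinone methide carbon: the ring can be closed by oxidising a plain ArCH2 of an open-chain diol and letting the remote hydroxyl add 1,6.
- The cyclisation precursor is a (3S,5S)-anti-1,7-diarylheptane-3,5-diol. Its C3 carbinol (future C2–O1) comes from hydroxyl-directed anti reduction of a β-hydroxy ketone, and its C5 carbinol (future C4) from an Ipc2B-mediated methyl ketone aldol.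
- The aldol joins silylated zingerone (C1–C4) to 3-(4-benzyloxy-3,5-dimethoxyphenyl)propanal (C5–C7), which is made from sinapic acid.
- Ring order: both benzene rings are bought; the oxane is the only ring made, in the penultimate step, and the guaiacyl silyl ether is removed last.

Key step: step 9

Remark on numbering: the oxane is numbered O1, C2 (carrying the 2-arylethyl chain), C4 (carbinol), C6 (aryl-bearing). On this numbering the target is (2S,4R,6S), all-cis. Heptane chains are numbered from the guaiacyl end.

Remark on the aldol reagent: (−)-Ipc2BCl is taken as the antipode that delivers a methyl ketone enolate to the Re face of an unbranched aldehyde. The sense should be confirmed on compound 10 (Mosher esters) before material is advanced; (+)-Ipc2BCl would be used if the opposite sense were found.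

**Route**

Step 1
Reactants: 1 sinapic acid
Product: 2 3-(4-hydroxy-3,5-dimethoxyphenyl)propanoic acid
Conditions: H2 (1 atm), 10% Pd/C, MeOH, rt
Reagents that add atoms: none
Why: Heterogeneous catalytic hydrogenation should saturate the cinnamate C=C while leaving the arene, the acid and the phenol untouched.

Step 2
Reactants: 2 3-(4-hydroxy-3,5-dimethoxyphenyl)propanoic acid
Product: 3 benzyl 3-(4-benzyloxy-3,5-dimethoxyphenyl)propanoate
Conditions: BnBr (2.5 equiv), K2CO3 (3 equiv), DMF, 60 °C
Reagents that add atoms: benzyl bromide, BrCc1ccccc1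
Why: Williamson O-alkylation of the phenoxide and the carboxylate in one operation should give the benzyl ether and a benzyl ester that is consumed in the next step.

Step 3
Reactants: 3 benzyl 3-(4-benzyloxy-3,5-dimethoxyphenyl)propanoate
Product: 4 3-(4-benzyloxy-3,5-dimethoxyphenyl)propan-1-ol
Conditions: LiAlH4, THF, 0 °C to rt
Reagents that add atoms: none
Why: Hydride reduction of the ester should give the primary alcohol, the aryl benzyl ether being inert to LiAlH4.

Step 4
Reactants: 4 3-(4-benzyloxy-3,5-dimethoxyphenyl)propan-1-ol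
Product: 5 3-(4-benzyloxy-3,5-dimethoxyphenyl)propanal
Conditions: TEMPO (10 mol%), PhI(OAc)2 (1.1 equiv), CH2Cl2, rt
Reagents that add atoms: none
Why: The oxoammonium (TEMPO) oxidation of a primary alcohol should stop cleanly at the aldehyde and does not attack the electron-rich arene.

Step 5
Reactants: 6 zingerone
Product: 7 4-[4-(tert-butyldimethylsilyloxy)-3-methoxyphenyl]butan-2-one
Conditions: TBSCl, imidazole, DMF, rt
Reagents that add atoms: tert-butyldimethylsilyl chloride, CC(C)(C)[Si](C)(C)Cl
Why: Imidazole-promoted silylation masks the guaiacyl phenol, which would otherwise quench the boron enolate and later compete as a second quinone methide precursor.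

Step 6
Reactants: 7 4-[4-(tert-butyldimethylsilyloxy)-3-methoxyphenyl]butan-2-one; 5 3-(4-benzyloxy-3,5-dimethoxyphenyl)propanal
Product: 10 (5S)-7-(4-benzyloxy-3,5-dimethoxyphenyl)-1-[4-(tert-butyldimethylsilyloxy)-3-methoxyphenyl]-5-hydroxyheptan-3-one, via enol diisopinocampheylborinate 8 (not isolated), via boron aldolate 9 (not isolated)
Conditions: 7, (−)-Ipc2BCl (1.3 equiv), Et3N (1.6 equiv), Et2O, 0 °C; then 5, −78 to −20 °C; then H2O2, MeOH, pH 7 buffer, 0 °C
Reagents that add atoms: none
Why: In this reagent-controlled boron aldol of a methyl ketone, Ipc2BCl/Et3N should enolise on the methyl side and the Ipc ligands should steer the enolate to the Re face of the aldehyde in a closed boron transition state, giving the 5S carbinol (future C4), with enantioselectivity expected to be moderate rather than complete.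

Step 7
Reactants: 10 (5S)-β-hydroxy ketone
Product: 11 (3S,5S)-7-(4-benzyloxy-3,5-dimethoxyphenyl)-1-[4-(tert-butyldimethylsilyloxy)-3-methoxyphenyl]heptane-3,5-diol
Conditions: Me4NBH(OAc)3 (5 equiv), MeCN–AcOH (1:1), −30 °C
Reagents that add atoms: none
Why: In the Evans–Saksena reduction the C5 hydroxyl exchanges onto boron and delivers hydride intramolecularly through a chair-like transition state, which should set the new C3 carbinol (S) 1,3-anti to C5.

Step 8
Reactants: 11 (3S,5S)-anti-diol with both phenols protected
Product: 12 (3S,5S)-1-[4-(tert-butyldimethylsilyloxy)-3-methoxyphenyl]-7-(4-hydroxy-3,5-dimethoxyphenyl)heptane-3,5-diol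
Conditions: H2 (1 atm), 10% Pd/C, EtOAc, rt
Reagents that add atoms: none
Why: Hydrogenolysis of the aryl benzyl ether should free only the syringyl phenol, since the aryl silyl ether and the secondary alcohols are inert to these conditions.

Step 9
Reactants: 12 (3S,5S)-anti-diol with free syringyl phenol
Product: 14 (2S,4R,6S)-2-{2-[4-(tert-butyldimethylsilyloxy)-3-methoxyphenyl]ethyl}-6-(4-hydroxy-3,5-dimethoxyphenyl)oxan-4-ol, via p-quinone methide 13 (not isolated)
Conditions: Ag2O (1.1 equiv), CH2Cl2, rt, dark; filter; CSA (10 mol%), CH2Cl2, 0 °C to rt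
Reagents that add atoms: none
Why: Ag2O should remove the phenolic hydrogen and one benzylic hydrogen of the 4-alkyl-2,6-dimethoxyphenol in a two-electron oxidation to give p-quinone methide 13, and acid activation of its carbonyl lets the heptane C3 hydroxyl add to the exocyclic methide carbon (oxa-1,6-addition) with rearomatisation, which forms the O1–C6 bond. The closest known reaction type is the Ag2O-generated p-quinone methide cyclisation of 4-alkyl-2,6-dimethoxyphenols and the biomimetic cycloetherification of diarylheptanoids and lignans. The oxane closes in a 6-exo-trig mode, whereas the other hydroxyl could only close an oxetane. The new stereocentre C6 is set by a chair in which the aryl group lies equatorial, cis to the equatorial C2 chain and C4 hydroxyl, and because the para-hydroxybenzylic C–O bond can re-ionise under the catalytic acid, any 2,6-trans isomer should drain to the all-equatorial (2S,4R,6S) isomer. Chemoselectivity between the two arenes rests on the single free phenol (the silylated guaiacyl ring cannot form a quinone methide), and holding the oxidant near one equivalent guards against a second oxidation of the product phenol.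

Step 10
Reactants: 14 silylated all-cis oxane
Product: 15 (2S,4R,6S)-6-(4-hydroxy-3,5-dimethoxyphenyl)-2-[2-(4-hydroxy-3-methoxyphenyl)ethyl]oxan-4-ol (CNP0302691.1)
Conditions: TBAF, AcOH (1:1, 1.5 equiv), THF, 0 °C
Reagents that add atoms: none
Why: Fluoride desilylation of the aryl silyl ether is driven by Si–F bond formation, and the acetic acid buffer keeps the phenols protonated so that the para-hydroxybenzylic ether should not open through a phenoxide.

**Compound list**

1 | sinapic acid | COc1cc(/C=C/C(=O)O)cc(OC)c1O | starting material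
2 | 3-(4-hydroxy-3,5-dimethoxyphenyl)propanoic acid | COc1cc(CCC(=O)O)cc(OC)c1O | intermediate
3 | benzyl 3-(4-benzyloxy-3,5-dimethoxyphenyl)propanoate | COc1cc(CCC(=O)OCc2ccccc2)cc(OC)c1OCc1ccccc1 | intermediate
4 | 3-(4-benzyloxy-3,5-dimethoxyphenyl)propan-1-ol | COc1cc(CCCO)cc(OC)c1OCc1ccccc1 | intermediate
5 | 3-(4-benzyloxy-3,5-dimethoxyphenyl)propanal | COc1cc(CCC=O)cc(OC)c1OCc1ccccc1 | intermediate
6 | zingerone | CC(=O)CCc1ccc(O)c(OC)c1 | starting material
7 | 4-[4-(tert-butyldimethylsilyloxy)-3-methoxyphenyl]butan-2-one | CC(=O)CCc1ccc(O[Si](C)(C)C(C)(C)C)c(OC)c1 | intermediate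
8 | enol diisopinocampheylborinate of 7 (terminal enolate, Ipc groups from (+)-α-pinene) | C=C(CCc1ccc(O[Si](C)(C)C(C)(C)C)c(OC)c1)OB([C@@H]1C[C@@H]2C[C@H]([C@H]1C)C2(C)C)[C@@H]1C[C@@H]2C[C@H]([C@H]1C)C2(C)C | intermediate (not isolated)
9 | O-diisopinocampheylboryl aldolate of 10 | COc1cc(CCC(=O)C[C@@H](OB([C@@H]2C[C@@H]3C[C@H]([C@H]2C)C3(C)C)[C@@H]2C[C@@H]3C[C@H]([C@H]2C)C3(C)C)CCc2cc(OC)c(OCc3ccccc3)c(OC)c2)ccc1O[Si](C)(C)C(C)(C)C | intermediate (not isolated)
10 | (5S)-7-(4-benzyloxy-3,5-dimethoxyphenyl)-1-[4-(tert-butyldimethylsilyloxy)-3-methoxyphenyl]-5-hydroxyheptan-3-one | COc1cc(CCC(=O)C[C@@H](O)CCc2cc(OC)c(OCc3ccccc3)c(OC)c2)ccc1O[Si](C)(C)C(C)(C)C | intermediate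
11 | (3S,5S)-7-(4-benzyloxy-3,5-dimethoxyphenyl)-1-[4-(tert-butyldimethylsilyloxy)-3-methoxyphenyl]heptane-3,5-diol | COc1cc(CC[C@H](O)C[C@@H](O)CCc2cc(OC)c(OCc3ccccc3)c(OC)c2)ccc1O[Si](C)(C)C(C)(C)C | intermediate
12 | (3S,5S)-1-[4-(tert-butyldimethylsilyloxy)-3-methoxyphenyl]-7-(4-hydroxy-3,5-dimethoxyphenyl)heptane-3,5-diol | COc1cc(CC[C@H](O)C[C@@H](O)CCc2cc(OC)c(O)c(OC)c2)ccc1O[Si](C)(C)C(C)(C)C | intermediate
13 | 4-{(3S,5S)-7-[4-(tert-butyldimethylsilyloxy)-3-methoxyphenyl]-3,5-dihydroxyheptylidene}-2,6-dimethoxycyclohexa-2,5-dien-1-one (p-quinone methide) | COc1cc(CC[C@H](O)C[C@@H](O)CC=C2C=C(OC)C(=O)C(OC)=C2)ccc1O[Si](C)(C)C(C)(C)C | intermediate (not isolated)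
14 | (2S,4R,6S)-2-{2-[4-(tert-butyldimethylsilyloxy)-3-methoxyphenyl]ethyl}-6-(4-hydroxy-3,5-dimethoxyphenyl)oxan-4-ol | COc1cc(CC[C@H]2C[C@@H](O)C[C@@H](c3cc(OC)c(O)c(OC)c3)O2)ccc1O[Si](C)(C)C(C)(C)C | intermediate
15 | (2S,4R,6S)-6-(4-hydroxy-3,5-dimethoxyphenyl)-2-[2-(4-hydroxy-3-methoxyphenyl)ethyl]oxan-4-ol | COc1cc(CC[C@H]2C[C@@H](O)C[C@@H](c3cc(OC)c(O)c(OC)c3)O2)ccc1O | target

**Step count**

Total steps: 10. Longest linear sequence: 9 steps (steps 1, 2, 3, 4, 6, 7, 8, 9, 10, from sinapic acid).

**Steps most likely to fail, with fallbacks**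

Step 9. The quinone methide may tautomerise to the 4-alkenylphenol, the product phenol may be oxidised a second time, or ring closure may lag behind intermolecular capture and give oligomers. The fallback separates oxidation from ring closure. It sets out from 12: quinone methide 13 is generated as before but run at once into methanol containing a trace of acid, so that the solvent captures it as the C7 methyl ether of diol 12 F1 (both C7 epimers, carbinol centres unchanged), a stable and isolable compound. F1 is then ionised with catalytic CSA in dry CH2Cl2; the para-hydroxybenzylic cation is trapped by the C3 hydroxyl under thermodynamic control with loss of methanol, and the route is rejoined at 14. Any oxane formed already in the methanol stage converges on the same product.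

Step 6. Facial discrimination by the Ipc ligands on an unbranched aldehyde may be only moderate, and the minor enantiomer would be carried through every later substrate-controlled step to the mirror-image product. The fallback sets both carbinols by catalyst control. It sets out from 7 and 3: the kinetic enolate of 7 (LiN(SiMe3)2, 2.2 equiv, THF, −78 to 0 °C) is acylated by benzyl ester 3 in a crossed Claisen condensation to give 7-(4-benzyloxy-3,5-dimethoxyphenyl)-1-[4-(tert-butyldimethylsilyloxy)-3-methoxyphenyl]heptane-3,5-dione F2. Asymmetric hydrogenation of F2 (H2, 50–100 atm, RuCl2[(S)-BINAP] cat., MeOH, 50 °C) should reduce both carbonyls to the (3S,5S)-anti-diol, the aryl benzyl ether being inert to the homogeneous ruthenium catalyst. The route is rejoined at 11, so that steps 6 and 7 are both replaced.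

Step 10. If the buffer does not hold, phenoxide formation on the syringyl ring can trigger retro-1,6-addition: the benzylic ether opens, and C6 is scrambled or the chain eliminates. The fallback moves the desilylation ahead of the ring closure. It sets out from 12: TBAF in THF gives (3S,5S)-7-(4-hydroxy-3,5-dimethoxyphenyl)-1-(4-hydroxy-3-methoxyphenyl)heptane-3,5-diol F3, in which no benzylic ether is yet present for base to open. F3 is oxidised with Ag2O (1.0 equiv, CH2Cl2), relying on the easier oxidation of the 2,6-dimethoxyphenol over the 2-methoxyphenol, to the syringyl p-quinone methide of the bis-phenol diol F4, which is cyclised with catalytic CSA as in step 9. The route is rejoined directly at 15.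

**Further compounds**

F1 | step 9 | C7 methyl ether of diol 12: 1-[4-(tert-butyldimethylsilyloxy)-3-methoxyphenyl]-7-(4-hydroxy-3,5-dimethoxyphenyl)-7-methoxyheptane-3,5-diol, carbinol centres as in 12, both C7 epimers | COc1cc(CC[C@H](O)C[C@@H](O)CC(OC)c2cc(OC)c(O)c(OC)c2)ccc1O[Si](C)(C)C(C)(C)C
F2 | step 6 | 7-(4-benzyloxy-3,5-dimethoxyphenyl)-1-[4-(tert-butyldimethylsilyloxy)-3-methoxyphenyl]heptane-3,5-dione | COc1cc(CCC(=O)CC(=O)CCc2cc(OC)c(OCc3ccccc3)c(OC)c2)ccc1O[Si](C)(C)C(C)(C)C
F3 | step 10 | (3S,5S)-7-(4-hydroxy-3,5-dimethoxyphenyl)-1-(4-hydroxy-3-methoxyphenyl)heptane-3,5-diol | COc1cc(CC[C@H](O)C[C@@H](O)CCc2cc(OC)c(O)c(OC)c2)ccc1O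
F4 | step 10 | 4-[(3S,5S)-3,5-dihydroxy-7-(4-hydroxy-3-methoxyphenyl)heptylidene]-2,6-dimethoxycyclohexa-2,5-dien-1-one | COc1cc(CC[C@H](O)C[C@@H](O)CC=C2C=C(OC)C(=O)C(OC)=C2)ccc1O
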